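## Retrosynthetic overview

- The target is cut first at C3–O (late enzymatic C–H hydroxylation of the 3-deoxy lactone), then at C12–C13 (primary iodide plus 3-bromofuran-2(5H)-one), the only C–C bond made.
- The iodide comes from a 9α-hydroxy-7-en-6-one hub: C8–H by axial protonation in a dissolving-metal reduction, C6–O by α-face hydride reduction of the ketone, then acetylation.
- The hub is cut at the key C9–O bond: aerobic γ-C–H hydroxylation of a 7-en-6-one, itself made by allylic oxidation (C6=O) of a Δ7 alkene.
- The Δ7 alkene comes from sclareol glycol by acetylation and dehydration.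
- No ring is formed: rings A and B are bought with sclareol glycol, the butenolide ring with the bromofuranone.

Assumption: sclareol glycol (ambradiol; also one LiAlH4 step from sclareolide) and 3-bromofuran-2(5H)-one are bought as such.

## Route

Step 1
Reactants: 1 sclareol glycol [(5S,8R,9R,10S)-13,14,15,16-tetranorlabdane-8α,12-diol]
Product: 2 8α-hydroxy-13,14,15,16-tetranorlabdan-12-yl acetate
Conditions: Ac2O (1.1 equiv), pyridine, DMAP (cat.), CH2Cl2, 0 °C
Reagents that add atoms: acetic anhydride CC(=O)OC(C)=O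
Why: Selective acylation of the primary alcohol; the tertiary 8α-alcohol does not react at 0 °C.

Step 2
Reactants: 2 8α-hydroxy-13,14,15,16-tetranorlabdan-12-yl acetate
Product: 3 13,14,15,16-tetranorlabd-7-en-12-yl acetate (9α-H)
Conditions: TsOH·H2O (5 mol%), PhMe, 70 °C, 30 min; AgNO3–SiO2 chromatography
Reagents that add atoms: none
Why: Acid-catalysed E1 dehydration: the C8 cation loses the axial 7α-H under kinetic control to give the ring-trisubstituted Δ7 alkene as the main isomer (Δ8(17) and Δ8(9) isomers are removed on AgNO3–silica), and the acetate blocks closure to the tetrahydrofuran.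

Step 3
Reactants: 3 13,14,15,16-tetranorlabd-7-en-12-yl acetate
Product: 4 6-oxo-13,14,15,16-tetranorlabd-7-en-12-yl acetate
Conditions: CrO3, 3,5-dimethylpyrazole, CH2Cl2, −20 °C
Reagents that add atoms: chromium trioxide O=[Cr](=O)=O
Why: Allylic oxidation with the CrO3–3,5-dimethylpyrazole complex: the C6 methylene is oxidised to the enone, as in the conversion of Δ7 sterols into 7-en-6-ones; no stereocenter is formed.

Step 4
Reactants: 4 6-oxo-13,14,15,16-tetranorlabd-7-en-12-yl acetate
Product: 6 9α-hydroxy-6-oxo-13,14,15,16-tetranorlabd-7-en-12-yl acetate, via 9α-hydroperoxide 5 (not isolated)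
Conditions: N-hydroxyphthalimide (20 mol%), AIBN (5 mol%), O2 (1 atm), MeCN, 70 °C; then PPh3, 0 °C
Reagents that add atoms: dioxygen O=O
Why: Proposed new method: site- and face-selective aerobic γ-C(sp3)–H hydroxylation of a β,β-disubstituted cyclohexenone by N-oxyl hydrogen-atom-transfer catalysis: the phthalimide-N-oxyl radical abstracts the axial 9α-H, the weakest C–H bond of 4 (tertiary and vinylogous to the C6 carbonyl, clearly weaker than the competing C17 methyl C–H, while the ring A C–H bonds are too strong for this N-oxyl), O2 adds to the delocalised radical at C9 on the α face (anti to the C10 methyl, keeping the enone conjugated), the peroxyl radical takes H from N-hydroxyphthalimide to carry the chain, the tertiary hydroperoxide cannot over-oxidise and PPh3 reduces it to the alcohol; closest known reaction type: N-hydroxyphthalimide/O2 allylic oxidation of isophorone-type enones and the SeO2 γ-hydroxylation (14α) of steroidal 7-en-6-ones, where SeO2 would here be expected to attack the C17 methyl.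

Step 5
Reactants: 6 9α-hydroxy-6-oxo-13,14,15,16-tetranorlabd-7-en-12-yl acetate
Product: 9 9α-hydroxy-6-oxo-13,14,15,16-tetranorlabdan-12-yl acetate (C8 methyl α; 8β-H), via lithium alkoxide 7 (not isolated), via dilithium enolate alkoxide 8 (not isolated)
Conditions: LiN(SiMe3)2 (1.05 equiv), THF, −78 °C; then Li (2.5 equiv), NH3(l)/THF, t-BuOH (1 equiv), −78 °C; then NH4Cl
Reagents that add atoms: none
Why: Dissolving-metal enone reduction: the C8 carbanion is protonated axially from the β face (Stork rule), which sets C8 with the methyl equatorial (α); the C9 hydroxyl is first made the lithium alkoxide so that it is a poor leaving group and cannot deliver a proton from the α face, and any primary acetate lost here converges in step 6.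

Step 6
Reactants: 9 9α-hydroxy-6-oxo-13,14,15,16-tetranorlabdan-12-yl acetate (C8 methyl α)
Product: 10 13,14,15,16-tetranorlabdane-6β,9α,12-triol (C8 methyl α; 8β-H)
Conditions: LiAlH4, THF, 0 °C to rt
Reagents that add atoms: none
Why: Hydride reduction: LiAlH4 attacks the C6 ketone from the α face because the β face is screened by the syn-axial methyls on C4 and C10, giving the axial 6β-alcohol, and it cleaves the primary acetate.

Step 7
Reactants: 10 13,14,15,16-tetranorlabdane-6β,9α,12-triol (C8 methyl α)
Product: 11 12-iodo-13,14,15,16-tetranorlabdane-6β,9α-diol (C8 methyl α)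
Conditions: PPh3, iodine, imidazole, CH2Cl2, 0 °C
Reagents that add atoms: iodine [I][I]
Why: Appel-type iodination: only the unhindered primary alcohol forms the alkoxyphosphonium ion and is displaced by iodide (SN2); the axial secondary and the tertiary alcohols do not react.

Step 8
Reactants: 11 12-iodo-13,14,15,16-tetranorlabdane-6β,9α-diol (C8 methyl α)
Product: 12 9α-hydroxy-12-iodo-13,14,15,16-tetranorlabdan-6β-yl acetate (C8 methyl α)
Conditions: Ac2O, Et3N, DMAP (10 mol%), CH2Cl2, rt to 35 °C
Reagents that add atoms: acetic anhydride CC(=O)OC(C)=O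
Why: DMAP-catalysed acylation of the secondary 6β-alcohol; the tertiary 9α-alcohol is too hindered to be acylated under these conditions.

Step 9
Reactants: 12 9α-hydroxy-12-iodo-13,14,15,16-tetranorlabdan-6β-yl acetate (C8 methyl α); 13 3-bromofuran-2(5H)-one
Product: 14 6β-acetoxy-9α-hydroxylabd-13-en-16,15-olide (C8 methyl α)
Conditions: NiBr2·(MeOCH2CH2OMe) (10 mol%), 4,4'-di-tert-butyl-2,2'-bipyridine (10 mol%), Zn (2 equiv), DMA, rt
Reagents that add atoms: none
Why: Nickel-catalysed reductive cross-electrophile coupling of a primary alkyl iodide with a vinyl bromide: the vinyl bromide adds oxidatively to nickel, the alkyl radical from the iodide is captured and reductive elimination forms the C12–C13 bond; the free tertiary alcohol, acetate and lactone are tolerated and no stereocenter is touched.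

Step 10
Reactants: 14 6β-acetoxy-9α-hydroxylabd-13-en-16,15-olide
Product: 15 6β-acetoxy-3β,9α-dihydroxylabd-13-en-16,15-olide (target CNP0513254.1)
Conditions: engineered cytochrome P450 BM3 variant (heme-iron monooxygenase), E. coli lysate, NADP+ (cat.), glucose dehydrogenase, D-glucose, air, KPi buffer pH 8.0, 5% DMSO, 25 °C
Reagents that add atoms: dioxygen O=O
Why: Enzymatic C–H hydroxylation by an engineered P450 BM3 of the family that hydroxylates sclareolide and sclareol at C3: ring A binds over the heme as in those substrates, the equatorial 3β-H is abstracted and oxygen rebound with retention gives the 3β-alcohol, leaving all other groups untouched.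

## Compound list

1 | sclareol glycol, (5S,8R,9R,10S)-13,14,15,16-tetranorlabdane-8α,12-diol | C1C[C@@](C)(O)[C@H](CCO)[C@@]2(C)CCCC(C)(C)[C@H]12 | starting material
2 | 8α-hydroxy-13,14,15,16-tetranorlabdan-12-yl acetate | C1C[C@@](C)(O)[C@H](CCOC(C)=O)[C@@]2(C)CCCC(C)(C)[C@H]12 | intermediate
3 | 13,14,15,16-tetranorlabd-7-en-12-yl acetate (5α-H, 9α-H, 10β-methyl) | C1C=C(C)[C@H](CCOC(C)=O)[C@@]2(C)CCCC(C)(C)[C@H]12 | intermediate
4 | 6-oxo-13,14,15,16-tetranorlabd-7-en-12-yl acetate | O=C1C=C(C)[C@H](CCOC(C)=O)[C@@]2(C)CCCC(C)(C)[C@H]12 | intermediate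
5 | 9α-hydroperoxy-6-oxo-13,14,15,16-tetranorlabd-7-en-12-yl acetate | O=C1C=C(C)[C@](OO)(CCOC(C)=O)[C@@]2(C)CCCC(C)(C)[C@H]12 | intermediate (not isolated)
6 | 9α-hydroxy-6-oxo-13,14,15,16-tetranorlabd-7-en-12-yl acetate | O=C1C=C(C)[C@](O)(CCOC(C)=O)[C@@]2(C)CCCC(C)(C)[C@H]12 | intermediate
7 | lithium 9α-alkoxide of 6 | O=C1C=C(C)[C@]([O-])(CCOC(C)=O)[C@@]2(C)CCCC(C)(C)[C@H]12.[Li+] | intermediate (not isolated)
8 | dilithium C6-enolate 9α-alkoxide, C8 methyl α, 8β-H | [O-]C1=C[C@@H](C)[C@]([O-])(CCOC(C)=O)[C@@]2(C)CCCC(C)(C)[C@H]12.[Li+].[Li+] | intermediate (not isolated)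
9 | 9α-hydroxy-6-oxo-13,14,15,16-tetranorlabdan-12-yl acetate, C8 methyl α, 8β-H | O=C1C[C@@H](C)[C@](O)(CCOC(C)=O)[C@@]2(C)CCCC(C)(C)[C@H]12 | intermediate
10 | 13,14,15,16-tetranorlabdane-6β,9α,12-triol, C8 methyl α, 8β-H | O[C@@H]1C[C@@H](C)[C@](O)(CCO)[C@@]2(C)CCCC(C)(C)[C@H]12 | intermediate
11 | 12-iodo-13,14,15,16-tetranorlabdane-6β,9α-diol, C8 methyl α | O[C@@H]1C[C@@H](C)[C@](O)(CCI)[C@@]2(C)CCCC(C)(C)[C@H]12 | intermediate
12 | 9α-hydroxy-12-iodo-13,14,15,16-tetranorlabdan-6β-yl acetate, C8 methyl α | CC(=O)O[C@@H]1C[C@@H](C)[C@](O)(CCI)[C@@]2(C)CCCC(C)(C)[C@H]12 | intermediate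
13 | 3-bromofuran-2(5H)-one | O=C1OCC=C1Br | starting material
14 | 6β-acetoxy-9α-hydroxylabd-13-en-16,15-olide, C8 methyl α, 8β-H | CC(=O)O[C@@H]1C[C@@H](C)[C@](O)(CCC2=CCOC2=O)[C@@]2(C)CCCC(C)(C)[C@H]12 | intermediate
15 | 6β-acetoxy-3β,9α-dihydroxylabd-13-en-16,15-olide (CNP0513254.1) | CC(=O)O[C@@H]1C[C@@H](C)[C@](O)(CCC2=CCOC2=O)[C@@]2(C)CC[C@H](O)C(C)(C)[C@H]12 | target

## Step count and risks

Total step count: 10. Longest linear sequence: 10 steps (1 to 15); 13 is bought.

The three steps most likely to fail:

Step 4 (the proposed new method). Risk: hydrogen abstraction at the C17 methyl, or slow chain propagation. The fallback is known chemistry and swaps the radical route for an ionic one. It sets out from 4. TMSCl, NaI and Et3N in MeCN at 25 °C (equilibrating conditions) give the homoannular dienol ether 12-acetoxy-6-(trimethylsilyloxy)-13,14,15,16-tetranorlabda-6,8-diene F1. Its electron-rich C8=C9 bond is epoxidised from the α face by dimethyldioxirane in acetone at −40 °C (vinylogous Rubottom oxidation). Loss of the silyl group on work-up gives the γ-hydroxy enone, and the fallback comes back to the route at 6.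

Step 5. Risk: reductive loss of the C9 oxygen from the γ-oxido enone. The fallback sets C8 by an intramolecular hydrogen shift instead of a protonation. It sets out from 6.
- TsNHNH2 (EtOH, AcOH cat.) gives the C6 tosylhydrazone of 6 F2.
- Catecholborane, then NaOAc·3H2O in refluxing CHCl3, gives the Δ6 alkene 9α-hydroxy-13,14,15,16-tetranorlabd-6-en-12-yl acetate (C8 methyl α) F3. This goes through the 6β-diazene, whose retro-ene loss of N2 delivers H to C8 on the β face.
- NBS in aqueous acetone opens the α-bromonium ion trans-diaxially to 7α-bromo-6β,9α-dihydroxy-13,14,15,16-tetranorlabdan-12-yl acetate F4. Water has to attack C6 between two syn-axial methyls, so this regiochemistry is the weak point of the fallback.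
- Bu3SnH/AIBN in PhH removes bromine to give 6β,9α-dihydroxy-13,14,15,16-tetranorlabdan-12-yl acetate F5.
- K2CO3 in MeOH cleaves the primary acetate, and the fallback comes back to the route at 10.

Step 10. Risk: the enzyme does not accept 14, or oxidises C2. The fallback replaces the enzyme by a small-molecule catalyst plus a reduction. It sets out from 14. The divalent iron complex [Fe(C20H26N4)(MeCN)2](SbF6)2 (C20H26N4 = (2S,2'S)-1,1'-bis(pyridin-2-ylmethyl)-2,2'-bipyrrolidine) with H2O2 and AcOH in MeCN oxidises the remote ring A methylenes. After separation from the 2-oxo isomer, which is expected to be the major product, this gives the 3-ketone 6β-acetoxy-9α-hydroxy-3-oxolabd-13-en-16,15-olide F6. NaBH4/CeCl3 in MeOH at −40 °C delivers hydride axially from the α face to give the equatorial 3β-alcohol, and the fallback comes back to the route at 15.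

Further compounds
F1 | step 4 | 12-acetoxy-6-(trimethylsilyloxy)-13,14,15,16-tetranorlabda-6,8-diene | C[Si](C)(C)OC1=CC(C)=C(CCOC(C)=O)[C@@]2(C)CCCC(C)(C)[C@H]12
F2 | step 5 | C6 tosylhydrazone of 6 | Cc1ccc(cc1)S(=O)(=O)NN=C1C=C(C)[C@](O)(CCOC(C)=O)[C@@]2(C)CCCC(C)(C)[C@H]12
F3 | step 5 | 9α-hydroxy-13,14,15,16-tetranorlabd-6-en-12-yl acetate (C8 methyl α, 8β-H) | C1=C[C@@H](C)[C@](O)(CCOC(C)=O)[C@@]2(C)CCCC(C)(C)[C@H]12
F4 | step 5 | 7α-bromo-6β,9α-dihydroxy-13,14,15,16-tetranorlabdan-12-yl acetate (C8 methyl α) | O[C@@H]1[C@@H](Br)[C@@H](C)[C@](O)(CCOC(C)=O)[C@@]2(C)CCCC(C)(C)[C@H]12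
F5 | step 5 | 6β,9α-dihydroxy-13,14,15,16-tetranorlabdan-12-yl acetate (C8 methyl α) | O[C@@H]1C[C@@H](C)[C@](O)(CCOC(C)=O)[C@@]2(C)CCCC(C)(C)[C@H]12
F6 | step 10 | 6β-acetoxy-9α-hydroxy-3-oxolabd-13-en-16,15-olide | CC(=O)O[C@@H]1C[C@@H](C)[C@](O)(CCC2=CCOC2=O)[C@@]2(C)CCC(=O)C(C)(C)[C@H]12
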